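Start with the easy step, E + Q to E.Q, and ask of each given number how far the outcome moves if that number is off.

the same everywhere: J 0.5 mol%; G 1.1 mM

| run | E | Q | time | remark |
|---|---|---|---|---|
| Thursday's | 0.10 M | 0.950 equiv (fed, over 2.50 d) | 2.5 d | a stirred flask in which Q is dosed at a steady rate over 2.50 d without added volume, worked up at 2.5 d |
| Tuesday's | 0.10 M | 0.950 equiv |  | one stirred flow tank at steady state, fed with the mixture as stated, mean residence time 2.5 d |
| Saturday's | 0.10 M (fed, over 2.50 d) | 0.950 equiv | 2.5 d | all but E at the start; E goes in evenly over 2.50 d, the run ends at 2.5 d |
| Friday's | 0.10 M | 0.950 equiv | 2.5 d | everything together in a closed stirred flask, run for 2.5 d |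

    J + G ⇌ J.G, settled at all times (K1 = 5300 /M)
    E + Q ⇌ D (K2 = 24 /M, k2 = 5.9 /M/h)
    E.Q + J ⇌ D + J, rate k3*[J]*[E.Q] forward; the back reaction follows from the equilibrium constant (k3 = 10 /M/h)
    E + Q ⇌ E.Q (K4 = 11 /M, k4 = 13 /M/h)

- the stated concentrations are those of everything mixed, before any reaction; amounts are the same in each set-up
- the feed brings no volume worth counting
- run time (Thursday's): 2.5 d

* the set-up with the highest amount of E.Q at the outlet or at the end, in percent of the E put in ("none" if the first two lie within 2 percentage points) (Thursday's / Tuesday's / Saturday's / Friday's / none)
* amount of E.Q at the outlet or at the end, in percent of the E put in, Thursday's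
* amount of E.Q at the outlet or at the end, in percent of the E put in, Tuesday's
* amount of E.Q at the outlet or at the end, in percent of the E put in, Saturday's
* amount of E.Q at the outlet or at the end, in percent of the E put in, Friday's

Test the rate constants first. In Friday's flask, as charged and by forward rate alone, E has a half-life of 0.56 h by E + Q to E.Q and 0.052 d by E + Q to D. Both are far shorter than the run of 2.5 d, so in Friday's flask an error in them shifts the time to balance and hardly the end point.

Test the catalyst next. Even with the whole of J free, E.Q to D has a forward time of 200 h, longer than the run. Its constant, 2.18, also asks for the same balance as the two uncatalysed steps, so treat the numbers of J and G as minor.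

That leaves the two balance constants. Divide 11 /M by 24 /M: 0.458 is the split, the ratio cE.Q / cD that both balances leave. This is thermodynamic control. Their sum, 35.0 /M, goes into the balance for the converted amount. Q is the limiting reagent, 0.0950 M against 0.10 M. Call the converted amount s:

s = 35.0 /M × (cE charged − s) × (cQ charged − s)

0.224 M is the sum that enters the root, and s = 0.0570 M

E.Q share = s × split / (1 + split) / cE charged = 17.9 %

Now test these two. With 2 times 11 /M the share becomes 29.2 %, and with 2 times 24 /M it becomes 12.0 %. These are the numbers to know well. Commit to 17.9 % for all four set-ups, so no set-up leads by 2 percentage points.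

The forecast gives 18.2 %, 18.4 %, 18.2 % and 17.9 % for Thursday's, Tuesday's, Saturday's and Friday's, and none as best, holding that “every set-up ends close to the same equilibrium”.

The simulation gives 18.2 %, 18.3 %, 18.2 % and 17.9 % in that order, and none as best. Left until 25.0 d, Friday's flask reads 17.9 %. Dividing the 17.9 % of Friday's flask at 2.5 d by the split gives a reckoned 39.1 % of D for that moment. In Saturday's flask D reads 38.4 %, and the split turns that into 17.6 % of E.Q, while the flask holds 18.2 %, a gap of 0.61 points.

The rate constants come from no measurement; the result is computed.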